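The product I wanted from red and ochre was the complex with one exchanged, and theta and zeta had to tell me how much of it a flask holds once it stops changing.

in all of them: starting complex 0.24 M

| flask | incoming ligand | leaving ligand | remark | time |
|---|---|---|---|---|
| theta | 0.094 M | 0.24 M | run made earlier |  |
| zeta | 0.16 M | 0.24 M | run made earlier |  |
| red | 0.240 M | 0.240 M |  | 20 h |
| ochre | 0.120 M | 0.240 M |  | 20 h |

| run | time / h | complex with one exchanged / % | complex with two exchanged / % |
|---|---|---|---|
| theta | 1.33 | 12.6 | 0.4 |
| theta | 3.00 | 20.5 | 0 |
| theta | 4.00 | 21.9 | 0.6 |
| theta | 6.00 | 25.9 | 0 |
| theta | 8.00 | 25.4 | 0.5 |
| theta | 10.0 | 25.2 | 0 |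
| zeta | 1.33 | 19.8 | 1.0 |
| zeta | 3.00 | 32.2 | 0.7 |
| zeta | 4.00 | 34.9 | 0.9 |
| zeta | 6.00 | 39.6 | 0.3 |
| zeta | 8.00 | 41.1 | 0.5 |
| zeta | 10.0 | 41.7 | 0.5 |

(scatter of a reading: 0.5 percentage points)

- which of these holds the largest part of the starting complex at the end of red (starting complex / complex with two exchanged / complex with one exchanged)
- which of these holds the largest part of the starting complex at the end of ochre (starting complex / complex with two exchanged / complex with one exchanged)
- how much complex with one exchanged is there at the end of red, in percent of the starting complex charged

- percent here means starting complex units held: one side product counts as two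
- what is said of complex with two exchanged includes idle adduct
- the numbers in the tables scatter with a standard deviation of 0.5 percentage points
- candidate steps: starting complex + incoming ligand <-> leaving ligand + complex with one exchanged; complex with one exchanged + incoming ligand <-> leaving ligand + complex with two exchanged; starting complex + complex with one exchanged -> side product; incoming ligand -> decomposition product; complex with two exchanged + incoming ligand <-> idle adduct

Did those runs stop? Zeta rose from 39.6% at 6.00 h to 41.7% at 10.0 h, and the asked 20 h is twice that last time, so I took red and ochre to be on their plateaus by then.

How many exchanges did I need to count? At zeta's last reading the complex with two exchanged was hardly any of the complex with one exchanged, so I counted one.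

What could I reckon the plateau from? I used the exchange quotient (the reaction quotient, or mass-action ratio): complex with one exchanged times leaving ligand over starting complex times incoming ligand, each as a fraction of the starting complex charged, with every unit not found as complex with one exchanged counted as starting complex. Zeta's last reading gave 4.06 and theta's gave 3.02, a factor of 1.34 apart, so this was a working number. I kept zeta's, since zeta held more incoming ligand than theta and so stood nearer red.

It put red at 54.5% complex with one exchanged and 45.5% starting complex, and ochre at 33.5% and 66.5%.

The forecast, working with a quotient of about 4, named complex with one exchanged for red at 52%, somewhat below my figure, and starting complex for ochre, adding of red: “The one-exchanged complex leads, but not by much.”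

Red gave 54.5% of complex with one exchanged, beside 12.7% starting complex and 31.5% side product, while ochre held 37.4% starting complex against 27.3% complex with one exchanged.

    starting complex + incoming ligand ⇌ leaving ligand + complex with one exchanged (K = 27.0, k = 4.00 × 10⁻⁴ L mol⁻¹ s⁻¹)
    complex with one exchanged + incoming ligand ⇌ leaving ligand + complex with two exchanged (K = 0.140, k = 0.00140 L mol⁻¹ s⁻¹)
    starting complex + complex with one exchanged → side product (k = 7.20 × 10⁻⁵ L mol⁻¹ s⁻¹)
    incoming ligand → decomposition product (k = 3.90 × 10⁻⁸ s⁻¹)
    complex with two exchanged + incoming ligand ⇌ idle adduct, settled at all times (K = 1.20 L mol⁻¹)

Taken on what stood in red at 20.0 h, with incoming ligand at 27.0% and leaving ligand at 173% of their own charges, the exchange quotient was 27.6, more than the 4.06 from zeta's balance. The neighbouring flask, red charged with 0.96 M of leaving ligand, held 44.5% complex with one exchanged, and its standing amounts gave about the same quotient, 28.3.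

The earlier runs and the new flask are calculated with made-up constants; the scatter is artificial.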